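**Plan**

1. Retrosynthetic cuts, in order: the O15–acyl ester bond; the C3 carbinol (back to the 3-ketone); the C9–H/Δ7 pair (back to the 7β-allylic alcohol of a Δ8-7-ketone); the C3–C4 bond of ring A; the C9–C11 bond; the C10–C1 and C10–CH3 bonds, which leaves (R)-carvone as ring B.
2. Forward: (R)-carvone is α′-methylated and α′-allylated (C10), the C11–C16 chain is joined at C9 by Barbier addition and oxidative enone transposition, the allyl group becomes the C1–C3 propanal, and ring A is then closed onto ring B by forming C3–C4.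
3. Enabling feature: C4 is a gem-dimethyl quaternary carbon between the C3 carbinol and the ring-fusion carbon C5, which is the footprint of an isopropenyl group on C5 (ring B has the carvone pattern, C8 methyl para to C5). Hydrogen-atom transfer to its CH2 gives a tertiary C4 radical placed 1,6 to a C3 aldehyde tethered through C10–C1–C2.
4. Stereochemistry: C5 from (R)-carvone; C10 by enolate allylation anti to isopropenyl; the trans ring fusion follows from C5 and C10; C9 by suprafacial retro-ene hydrogen delivery from a 7α-diazene (7β-OH from Luche reduction); C3 (3α, axial) by LiBH(s-Bu)3 reduction of the 3-ketone; C13 from (R)-3-methylglutaric acid monomethyl ester; the ester α-carbon from (R)-2-methylbutanoic acid.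

Key step: step 11

Remark: the target is read as (13S)-3α-hydroxylabd-7-en-15-yl (2R)-2-methylbutanoate (5α-H, 9α-H, 10β-CH3, axial 3R hydroxyl), and both chiral acids are taken as purchasable single enantiomers. Labdane numbering is used: ring A = C1–C5 and C10, ring B = C5–C10, chain C11–C15 with C16 on C13, C17 on C8, C18/C19 on C4, C20 on C10; α is the face opposite C20.

**Route**

Step 1
Reactants: 1 (R)-3-methylglutaric acid monomethyl ester
Product: 2 methyl (3R)-5-hydroxy-3-methylpentanoate
Conditions: BH3·SMe2, THF, 0 °C → rt; then MeOH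
Reagents that add atoms: none
Why: Borane reduces the free carboxylic acid much faster than the methyl ester (chemoselective borane reduction), and the stereocentre is not touched.

Step 2
Reactants: 2 methyl (3R)-5-hydroxy-3-methylpentanoate
Product: 3 methyl (3R)-5-[(tert-butyldimethylsilyl)oxy]-3-methylpentanoate
Conditions: TBSCl, imidazole, CH2Cl2, 0 °C → rt
Reagents that add atoms: tert-butyldimethylsilyl chloride, CC(C)(C)[Si](C)(C)Cl
Why: Standard silylation of a primary alcohol, done at once so that the hydroxy ester cannot lactonise.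

Step 3
Reactants: 3 methyl (3R)-5-[(tert-butyldimethylsilyl)oxy]-3-methylpentanoate
Product: 4 (3S)-5-[(tert-butyldimethylsilyl)oxy]-3-methylpentan-1-ol
Conditions: LiAlH4, Et2O, 0 °C; then H2O
Reagents that add atoms: none
Why: Hydride reduction of the ester to the primary alcohol, which the silyl ether survives at 0 °C.

Step 4
Reactants: 4 (3S)-5-[(tert-butyldimethylsilyl)oxy]-3-methylpentan-1-ol
Product: 5 [(3R)-5-bromo-3-methylpentyl]oxy(tert-butyl)dimethylsilane
Conditions: CBr4, PPh3, CH2Cl2, 0 °C
Reagents that add atoms: carbon tetrabromide, BrC(Br)(Br)Br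
Why: The Appel reaction converts the primary alcohol into the bromide under near-neutral conditions that leave the silyl ether and the remote stereocentre intact.

Step 5
Reactants: 6 (R)-(−)-carvone
Product: 8 6-methylcarvone as a mixture of C6 epimers (trans epimer drawn), via lithium dienolate 7 (not isolated)
Conditions: LiN(i-Pr)2, THF, −78 °C; then MeI, −78 → 0 °C
Reagents that add atoms: iodomethane, CI
Why: Kinetic deprotonation occurs at the α′-methylene and the cross-conjugated enolate is C-methylated (enolate alkylation); the new centre is erased in step 6.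

Step 6
Reactants: 8 6-methylcarvone (epimer mixture)
Product: 10 (5S,6S)-6-allyl-2,6-dimethyl-5-(prop-1-en-2-yl)cyclohex-2-en-1-one, via lithium dienolate 9 (not isolated)
Conditions: LiN(i-Pr)2, THF, −78 °C; then allyl bromide, DMPU, −78 °C → rt
Reagents that add atoms: allyl bromide, C=CCBr
Why: In this second α′-enolate alkylation allyl bromide approaches anti to the neighbouring isopropenyl group, which sets the quaternary carbon (later C10) with methyl cis and allyl trans to isopropenyl.

Step 7
Reactants: 5 [(3R)-5-bromo-3-methylpentyl]oxy(tert-butyl)dimethylsilane; 10 (5S,6S)-6-allyl-2,6-dimethyl-5-(prop-1-en-2-yl)cyclohex-2-en-1-one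
Product: 12 (5S,6S)-6-allyl-1-[(3S)-5-[(tert-butyldimethylsilyl)oxy]-3-methylpentyl]-2,6-dimethyl-5-(prop-1-en-2-yl)cyclohex-2-en-1-ol as C1 epimers (1S drawn), via alkyllithium 11 (not isolated)
Conditions: Li (excess), THF, ultrasound, 0 → 20 °C; then H2O
Reagents that add atoms: none
Why: In this Barbier reaction the alkyllithium formed on the metal adds 1,2 to the hindered ketone, which has no α′-hydrogen to lose; both carbinol epimers serve because this carbon becomes sp2 in step 8.

Step 8
Reactants: 12 tertiary allylic alcohol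
Product: 13 (4S,5S)-4-allyl-3-[(3S)-5-[(tert-butyldimethylsilyl)oxy]-3-methylpentyl]-2,4-dimethyl-5-(prop-1-en-2-yl)cyclohex-2-en-1-one
Conditions: pyridinium chlorochromate (C5H5NH[CrO3Cl], 3 equiv), silica gel, CH2Cl2, rt
Reagents that add atoms: pyridinium chlorochromate, [O-][Cr](=O)(=O)Cl.c1cc[nH+]cc1
Why: In this Babler–Dauben oxidative transposition the tertiary allylic chromate ester shifts [3,3] to the unhindered secondary allylic position and is oxidised there, giving the transposed enone (C7 ketone) with the chain on C9.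

Step 9
Reactants: 13 transposed enone
Product: 15 (4S,5S)-3-[(3S)-5-[(tert-butyldimethylsilyl)oxy]-3-methylpentyl]-4-(3-hydroxypropyl)-2,4-dimethyl-5-(prop-1-en-2-yl)cyclohex-2-en-1-one, via alkyl catecholboronate 14 (not isolated)
Conditions: catecholborane, RhCl(PPh3)3 (2 mol %), THF, 0 °C → rt; then 30% H2O2, pH 7 phosphate buffer, EtOH, 0 °C
Reagents that add atoms: hydrogen peroxide, OO
Why: Rhodium-catalysed hydroboration selects the monosubstituted alkene over the 1,1-disubstituted isopropenyl group and, unlike the uncatalysed reaction, spares the ketone; buffered oxidation gives the anti-Markovnikov primary alcohol without epoxidising the enone.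

Step 10
Reactants: 15 enone primary alcohol
Product: 16 (4S,5S)-3-[(3S)-5-[(tert-butyldimethylsilyl)oxy]-3-methylpentyl]-2,4-dimethyl-4-(3-oxopropyl)-5-(prop-1-en-2-yl)cyclohex-2-en-1-one
Conditions: Dess–Martin periodinane, CH2Cl2, 0 °C → rt
Reagents that add atoms: none
Why: Dess–Martin oxidation stops cleanly at the aldehyde and does not touch the alkenes or the silyl ether.

Step 11
Reactants: 16 enone aldehyde
Product: 19 15-[(tert-butyldimethylsilyl)oxy]-3β-hydroxylabd-8-en-7-one, via tertiary C4 radical 17 (not isolated), via C3 alkoxy radical 18 (not isolated)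
Conditions: Fe(acac)3 (0.3 equiv), PhSiH3 (2.5 equiv), EtOH, 60 °C, Ar
Reagents that add atoms: none
Why: An iron hydride formed from Fe(acac)3 and PhSiH3 transfers a hydrogen atom to the CH2 of the electron-rich isopropenyl group (Markovnikov MHAT) to give the tertiary C4 radical 17, which adds to the aldehyde carbon C3, and the alkoxy radical 18 is reduced by divalent iron and protonated by ethanol. The closest known reaction types are the iron-mediated HAT-initiated radical cyclisation of alkene-tethered ketones and the intermolecular HAT coupling of unactivated alkenes with aldehydes. Ring A closes in the 6-exo-trig mode through a chair in which the radical-bearing group on C5 and the propanal chain on C10 are both equatorial on ring B, so the trans ring fusion (5α-H, 10β-CH3) follows from the two existing stereocentres. C4 becomes the non-stereogenic gem-dimethyl quaternary carbon, and C3 is expected mainly as the equatorial 3β-alkoxide (C=O pseudo-equatorial in the chair), a configuration the route does not rely on because C3 is reset in steps 14 and 15. The selectivity needed is hydrogen-atom transfer to the isopropenyl group only, which the substrate secures because its one other C=C bond is the electron-poor tetrasubstituted enone, a poor HAT acceptor that the C4 radical cannot reach through a ring of workable size.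

Step 12
Reactants: 19 15-[(tert-butyldimethylsilyl)oxy]-3β-hydroxylabd-8-en-7-one
Product: 20 15-[(tert-butyldimethylsilyl)oxy]labd-8-ene-3β,7β-diol
Conditions: NaBH4, CeCl3·7H2O, MeOH, −20 °C
Reagents that add atoms: none
Why: Luche reduction gives 1,2-reduction of the enone, with hydride entering along the axial (α) trajectory of the rigid trans-decalin, as in carvone → cis-carveol, to give the pseudo-equatorial 7β-alcohol.

Step 13
Reactants: 20 15-[(tert-butyldimethylsilyl)oxy]labd-8-ene-3β,7β-diol
Product: 23 15-[(tert-butyldimethylsilyl)oxy]labd-7-en-3β-ol, via allylic sulfonylhydrazine 21 (not isolated), via allylic diazene 22 (not isolated)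
Conditions: 2-nitrobenzenesulfonylhydrazide, PPh3, diethyl azodicarboxylate, N-methylmorpholine, −30 °C → rt
Reagents that add atoms: none
Why: In this reductive 1,3-transposition of an allylic alcohol, Mitsunobu displacement of the 7β-hydroxyl with inversion (the neopentyl 3β-hydroxyl is too hindered to react), loss of sulfinic acid and retro-ene expulsion of N2 from the 7α-diazene deliver hydrogen suprafacially to the α face of C9 as the double bond moves to C7–C8, so the C7 configuration is transferred to C9 (9α-H).

Step 14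
Reactants: 23 15-[(tert-butyldimethylsilyl)oxy]labd-7-en-3β-ol
Product: 24 15-[(tert-butyldimethylsilyl)oxy]labd-7-en-3-one
Conditions: Dess–Martin periodinane, CH2Cl2, rt
Reagents that add atoms: none
Why: Dess–Martin oxidation of the hindered secondary alcohol gives the 3-ketone and erases the C3 configuration from step 11, so either C3 epimer converges here.

Step 15
Reactants: 24 15-[(tert-butyldimethylsilyl)oxy]labd-7-en-3-one
Product: 25 15-[(tert-butyldimethylsilyl)oxy]labd-7-en-3α-ol
Conditions: LiBH(s-Bu)3, THF, −78 °C; then H2O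
Reagents that add atoms: none
Why: Under steric approach control the bulky trialkylborohydride avoids the axial trajectory past the axial hydrogens on C1 and C5 and attacks equatorially, giving the axial 3α-alcohol (3R), as is usual for 4,4-dimethyl-3-keto terpenoids.

Step 16
Reactants: 25 15-[(tert-butyldimethylsilyl)oxy]labd-7-en-3α-ol
Product: 26 (13S)-labd-7-ene-3α,15-diol
Conditions: Bu4NF, THF, rt
Reagents that add atoms: none
Why: Fluoride cleaves the primary silyl ether without affecting the alkene or the secondary alcohol.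

Step 17
Reactants: 26 (13S)-labd-7-ene-3α,15-diol; 27 (R)-2-methylbutanoic acid
Product: 28 (13S)-3α-hydroxylabd-7-en-15-yl (2R)-2-methylbutanoate
Conditions: DCC, DMAP (10 mol %), CH2Cl2, 0 °C
Reagents that add atoms: none
Why: Steglich esterification acylates the unhindered primary 15-hydroxyl far faster than the axial neopentyl 3α-hydroxyl, and carbodiimide activation with catalytic DMAP at 0 °C should not epimerise the acid α-carbon.

**Compound list**

1 | (R)-3-methylglutaric acid monomethyl ester, (3R)-5-methoxy-3-methyl-5-oxopentanoic acid | OC(=O)C[C@@H](C)CC(=O)OC | starting material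
2 | methyl (3R)-5-hydroxy-3-methylpentanoate | OCC[C@@H](C)CC(=O)OC | intermediate
3 | methyl (3R)-5-[(tert-butyldimethylsilyl)oxy]-3-methylpentanoate | CC(C)(C)[Si](C)(C)OCC[C@@H](C)CC(=O)OC | intermediate
4 | (3S)-5-[(tert-butyldimethylsilyl)oxy]-3-methylpentan-1-ol | CC(C)(C)[Si](C)(C)OCC[C@@H](C)CCO | intermediate
5 | [(3R)-5-bromo-3-methylpentyl]oxy(tert-butyl)dimethylsilane | CC(C)(C)[Si](C)(C)OCC[C@@H](C)CCBr | intermediate
6 | (R)-(−)-carvone, (5R)-2-methyl-5-(prop-1-en-2-yl)cyclohex-2-en-1-one | CC(=C)[C@@H]1CC=C(C)C(=O)C1 | starting material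
7 | lithium dienolate of carvone (deprotonated at C6) | [Li]OC1=C[C@H](C(C)=C)CC=C1C | intermediate
8 | (5R,6S)-2,6-dimethyl-5-(prop-1-en-2-yl)cyclohex-2-en-1-one (trans-6-methylcarvone drawn; its C6 epimer is carried along) | O=C1C(C)=CC[C@@H](C(C)=C)[C@@H]1C | intermediate
9 | lithium dienolate of 6-methylcarvone | [Li]OC1=C(C)[C@H](C(C)=C)CC=C1C | intermediate
10 | (5S,6S)-6-allyl-2,6-dimethyl-5-(prop-1-en-2-yl)cyclohex-2-en-1-one (allyl trans to isopropenyl) | O=C1C(C)=CC[C@@H](C(C)=C)[C@]1(C)CC=C | intermediate
11 | [(3S)-5-[(tert-butyldimethylsilyl)oxy]-3-methylpentyl]lithium | CC(C)(C)[Si](C)(C)OCC[C@@H](C)CC[Li] | intermediate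
12 | (5S,6S)-6-allyl-1-[(3S)-5-[(tert-butyldimethylsilyl)oxy]-3-methylpentyl]-2,6-dimethyl-5-(prop-1-en-2-yl)cyclohex-2-en-1-ol (1S epimer drawn; both C1 epimers used) | CC(C)(C)[Si](C)(C)OCC[C@@H](C)CC[C@]1(O)C(C)=CC[C@@H](C(C)=C)[C@]1(C)CC=C | intermediate
13 | (4S,5S)-4-allyl-3-[(3S)-5-[(tert-butyldimethylsilyl)oxy]-3-methylpentyl]-2,4-dimethyl-5-(prop-1-en-2-yl)cyclohex-2-en-1-one | CC(C)(C)[Si](C)(C)OCC[C@@H](C)CCC1=C(C)C(=O)C[C@@H](C(C)=C)[C@]1(C)CC=C | intermediate
14 | 2-alkyl-1,3,2-benzodioxaborole from hydroboration of the allyl group of 13 | CC(C)(C)[Si](C)(C)OCC[C@@H](C)CCC1=C(C)C(=O)C[C@@H](C(C)=C)[C@]1(C)CCCB2Oc3ccccc3O2 | intermediate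
15 | (4S,5S)-3-[(3S)-5-[(tert-butyldimethylsilyl)oxy]-3-methylpentyl]-4-(3-hydroxypropyl)-2,4-dimethyl-5-(prop-1-en-2-yl)cyclohex-2-en-1-one | CC(C)(C)[Si](C)(C)OCC[C@@H](C)CCC1=C(C)C(=O)C[C@@H](C(C)=C)[C@]1(C)CCCO | intermediate
16 | (4S,5S)-3-[(3S)-5-[(tert-butyldimethylsilyl)oxy]-3-methylpentyl]-2,4-dimethyl-4-(3-oxopropyl)-5-(prop-1-en-2-yl)cyclohex-2-en-1-one | CC(C)(C)[Si](C)(C)OCC[C@@H](C)CCC1=C(C)C(=O)C[C@@H](C(C)=C)[C@]1(C)CCC=O | intermediate
17 | tertiary C4 radical (2-propyl radical on C5) formed from 16 | CC(C)(C)[Si](C)(C)OCC[C@@H](C)CCC1=C(C)C(=O)C[C@@H]([C](C)C)[C@]1(C)CCC=O | intermediate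
18 | 3β-oxyl (alkoxy) radical of 19 | CC(C)(C)[Si](C)(C)OCC[C@@H](C)CCC1=C(C)C(=O)C[C@H]2C(C)(C)[C@@H]([O])CC[C@]12C | intermediate
19 | 15-[(tert-butyldimethylsilyl)oxy]-3β-hydroxylabd-8-en-7-one | CC(C)(C)[Si](C)(C)OCC[C@@H](C)CCC1=C(C)C(=O)C[C@H]2C(C)(C)[C@@H](O)CC[C@]12C | intermediate
20 | 15-[(tert-butyldimethylsilyl)oxy]labd-8-ene-3β,7β-diol | CC(C)(C)[Si](C)(C)OCC[C@@H](C)CCC1=C(C)[C@@H](O)C[C@H]2C(C)(C)[C@@H](O)CC[C@]12C | intermediate
21 | 15-[(tert-butyldimethylsilyl)oxy]-7α-[1-(2-nitrophenylsulfonyl)hydrazin-1-yl]labd-8-en-3β-ol | CC(C)(C)[Si](C)(C)OCC[C@@H](C)CCC1=C(C)[C@H](N(N)S(=O)(=O)c3ccccc3[N+](=O)[O-])C[C@H]2C(C)(C)[C@@H](O)CC[C@]12C | intermediate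
22 | 15-[(tert-butyldimethylsilyl)oxy]-7α-diazenyllabd-8-en-3β-ol | CC(C)(C)[Si](C)(C)OCC[C@@H](C)CCC1=C(C)[C@H](N=N)C[C@H]2C(C)(C)[C@@H](O)CC[C@]12C | intermediate
23 | 15-[(tert-butyldimethylsilyl)oxy]labd-7-en-3β-ol | CC(C)(C)[Si](C)(C)OCC[C@@H](C)CC[C@H]1C(C)=CC[C@H]2C(C)(C)[C@@H](O)CC[C@]12C | intermediate
24 | 15-[(tert-butyldimethylsilyl)oxy]labd-7-en-3-one | CC(C)(C)[Si](C)(C)OCC[C@@H](C)CC[C@H]1C(C)=CC[C@H]2C(C)(C)C(=O)CC[C@]12C | intermediate
25 | 15-[(tert-butyldimethylsilyl)oxy]labd-7-en-3α-ol | CC(C)(C)[Si](C)(C)OCC[C@@H](C)CC[C@H]1C(C)=CC[C@H]2C(C)(C)[C@H](O)CC[C@]12C | intermediate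
26 | (13S)-labd-7-ene-3α,15-diol | OCC[C@@H](C)CC[C@H]1C(C)=CC[C@H]2C(C)(C)[C@H](O)CC[C@]12C | intermediate
27 | (R)-2-methylbutanoic acid | CC[C@@H](C)C(=O)O | starting material
28 | (13S)-3α-hydroxylabd-7-en-15-yl (2R)-2-methylbutanoate | CC[C@@H](C)C(=O)OCC[C@@H](C)CC[C@H]1C(C)=CC[C@H]2C(C)(C)[C@H](O)CC[C@]12C | target

**Step count and risks**

Total: 17 steps. Longest linear sequence: 15 steps (steps 1–4, then 7–17).

Step 11 (key ring closure). The ring closure may be reversible (β-scission of the alkoxy radical), and the aldehyde may be reduced by the silane or acetalised, so that plain hydrogenation of the isopropenyl group outruns cyclisation. The fallback replaces the aldehyde by a nitrile as radical acceptor; it sets out from alcohol 15 and comes back at 19. One-pot oxidation–ammoxidation (TEMPO, PhI(OAc)2, NH4OAc, MeCN/H2O) should give the nitrile analogue of 16, 3-[ring]propanenitrile F1. The same Fe(acac)3/PhSiH3/EtOH conditions (a known HAT cyclisation onto nitriles) should close ring A onto the C≡N carbon, which is inert to the silane and gives an iminyl radical that does not reopen, to deliver the N–H ketimine F2. Acidic work-up hydrolyses it to 15-[(tert-butyldimethylsilyl)oxy]labd-8-ene-3,7-dione F3. NaBH4 in MeOH/CH2Cl2 at −78 °C should reduce the saturated 3-ketone in preference to the conjugated 7-ketone by axial attack, giving 19.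

Step 13. Mitsunobu displacement at the allylic carbinol next to the C8 methyl may be slow, with elimination to a diene or decomposition of the sulfonylhydrazide competing. The fallback sets out from 20 and comes back at 23. Selective acylation of the allylic hydroxyl (ClCO2Me, pyridine, CH2Cl2, 0 °C) should give the 7β-methyl carbonate F4. Hydrogenolysis with Pd(OAc)2, PBu3 and HCO2NH4 in dioxane at reflux ionises the carbonate with inversion, so zerovalent palladium ends on the α face, and the palladium formate transfers hydride on that face to the more substituted allyl terminus C9, giving 23 (9α-H, Δ7) directly.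

Step 9. Discrimination between the allyl and isopropenyl groups may be insufficient, a rhodium hydride may isomerise the allyl group, or the enone carbonyl may be reduced. The fallback sets out from 13 and comes back at aldehyde 16 without passing through 15. It is an aldehyde-selective (anti-Markovnikov) Wacker-type oxidation of the terminal alkene (PdCl2(PhCN)2, CuCl2·2H2O, AgNO2, t-BuOH/MeNO2, O2, rt), which leaves the 1,1-disubstituted isopropenyl group untouched; no new compound is made (F0).

**Further compounds**

F1 | step 11 | 3-[(1S,6S)-2-[(3S)-5-[(tert-butyldimethylsilyl)oxy]-3-methylpentyl]-1,3-dimethyl-4-oxo-6-(prop-1-en-2-yl)cyclohex-2-en-1-yl]propanenitrile | CC(C)(C)[Si](C)(C)OCC[C@@H](C)CCC1=C(C)C(=O)C[C@@H](C(C)=C)[C@]1(C)CCC#N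
F2 | step 11 | 15-[(tert-butyldimethylsilyl)oxy]-3-iminolabd-8-en-7-one (N–H ketimine) | CC(C)(C)[Si](C)(C)OCC[C@@H](C)CCC1=C(C)C(=O)C[C@H]2C(C)(C)C(=N)CC[C@]12C
F3 | step 11 | 15-[(tert-butyldimethylsilyl)oxy]labd-8-ene-3,7-dione | CC(C)(C)[Si](C)(C)OCC[C@@H](C)CCC1=C(C)C(=O)C[C@H]2C(C)(C)C(=O)CC[C@]12C
F4 | step 13 | 15-[(tert-butyldimethylsilyl)oxy]-3β-hydroxylabd-8-en-7β-yl methyl carbonate | CC(C)(C)[Si](C)(C)OCC[C@@H](C)CCC1=C(C)[C@@H](OC(=O)OC)C[C@H]2C(C)(C)[C@@H](O)CC[C@]12C
F0 | step 9 | none | none
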